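**Abbreviations:** Bn = benzyl, TBS = tert-butyldimethylsilyl, TBDPS = tert-butyldiphenylsilyl. Ring B is numbered C1 (CH–aryl), C2 (CH–C9), C3 (C–C10), C4 (=CH), C4a and C8a (fusion carbons); ring A carries OMe on C6 and the oxygen function on C7.

## The problem

Compound 24 is a 1-aryl-1,2-dihydronaphthalene. Benzene ring A is fused to the partly saturated ring B, and every functional carbon sits on ring B: C1 bears the 4-hydroxy-3-methoxyphenyl (guaiacyl) ring, C2 the acetoxymethyl carbon C9, C3 the formyl carbon C10, and C3=C4 is conjugated with ring A and the aldehyde. The only stereocentres are the neighbours C1 (S) and C2 (R), trans to each other. Nothing else can relay chirality, so the cleanest answer is to create both in the bond that closes ring B, where a catalyst can fix C2 and the ring transition state can fix C1 relative to it. C9 and C10 come from the same oxidation level in any four-carbon building block and end as acetate and aldehyde, so the two arms must be told apart early; the two phenols must end free beside an aliphatic acetate. The dienal of ring B loses two hydrogens to an arylnaphthalene under dehydrogenating oxidants and excludes hydrogenolysis. C1–H is doubly benzylic, and an aldehyde placed on C2 is an α-branched β,γ-unsaturated aldehyde that epimerizes and conjugates readily. The synthesis is opened by the fact that C1 is the benzylic carbon para to the phenolic OH of the pendant ring, hence the exocyclic carbon of a para-quinone methide once a leaving group on C1 departs. C2 turns nucleophilic when C9 is an aldehyde (enamine), and the (E)-C3=C4 alkene on ring A holds C2 next to C1.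

## Retrosynthesis

**24 ⇐ 23 ⇐ 22 ⇐ 21 ⇐ 20 ⇐ 19.** No skeletal bond is cut. The C10 aldehyde goes back to an allylic alcohol held as a TBDPS ether, the C9 acetate to a primary alcohol, and both phenols to benzyl ethers. The enal is made late (MnO2 on 22) because it is the most fragile group. Acetylation is done while C10 is still silylated (20 → 21), which settles the C9/C10 differentiation without a selectivity question. The guaiacyl phenol, free in the key step, is benzylated again in 20. Leaving it free would require acetylating an alcohol beside a phenol; acetylating it too would require a final selective ester cleavage beside the C9 acetate and the enal. With two benzyl ethers one BCl3 step (23 → 24) ends the synthesis. The forward steps must not aromatize ring B.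

**19 ⇐ 18 ⇐ 17 ⇐ 16.** The C1–C2 bond is cut. Cutting C4–C4a would leave both stereocentres to acyclic chemistry, and cutting C1–C8a (Friedel–Crafts) would not address C2. C1–C2 alone lies between the two stereocentres, so this cut removes both together with the ring. C1 becomes the exocyclic carbon of para-quinone methide 17 and C2 the α-carbon of the C9 aldehyde. Precursor 16 is an open-chain aldehyde whose single stereocentre is lost on ionization, so the racemate serves. The forward reaction must generate 17 where the enamine survives, attack through C2 only, set C2 by the catalyst and C1 by the closure, and pass the labile aldehyde 18 on to 19 at once.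

**16 ⇐ 15 ⇐ 14 ⇐ 12.** Only C–O bonds and the oxidation level of C9 change. The free phenol must appear last, because oxidants that make aldehydes also attack an electron-rich 4-hydroxybenzyl system. C9 is therefore oxidized while the phenol is silylated (14 → 15), and the aryl silyl ether is removed afterwards with buffered fluoride (15 → 16). A free benzhydrol beside the primary alcohol would turn the oxidation into a selectivity problem, so the carbinol of 12 is carried as its methyl ether. The acidic methanol that cleaves the temporary TBS ether on C9 also forms this ether (12 → 14), and the ether ionizes to 17 as the carbinol would. This requires the aryl TBS ether and the TBDPS ether to outlast camphorsulfonic acid in methanol, and the TBDPS ether to outlast a short fluoride treatment.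

**12 ⇐ 11 + 10 (11 from 8).** The C1–C8a bond is cut as aryl anion plus aldehyde: aryllithium 11, from bromide 8 by bromine–lithium exchange, adds to silylated vanillin 10. The opposite polarity would need a second formyl group on ring A, whereas the bromine is already in 6-bromovanillin 1. The cut gives two pieces of similar size and asks only that 8 carry no acidic or electrophilic group.

**8 ⇐ 7 ⇐ 6 ⇐ 5 ⇐ 4 ⇐ 2 + 3.** The C3=C4 bond is cut by a Stobbe condensation of aldehyde 2 with dimethyl succinate 3. Compared with an olefination using a purpose-built phosphonate, it uses a bulk diester and gives the (E)-alkene with ring A cis to the CH2CO2H arm, the geometry ring B needs. It also delivers the arms already different (acid = C9, ester = C10). Borane reduces the acid only (4 → 5), C9–OH takes a temporary TBS group (6), i-Bu2AlH reduces the ester (7), and C10–OH takes the lasting TBDPS group (8). The sequence must keep the alkene geometry and silylate 5 before it can lactonize.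

**2 ⇐ 1 and 10 ⇐ 9.** Benzylation of 1 and silylation of vanillin 9. Benzyl is used on ring A because it must pass alkoxide at reflux, hydrides, butyllithium, acid and fluoride. Silyl is used on the guaiacyl ring because it must come off under the mildest conditions just before the key step.

## Roads not taken

**Alternative 1:** C3–C4 is cut as a one-carbon ring contraction, leading to the bromomethyl β-keto ester A2, a 3-aryl-indan-1-one available by Nazarov cyclization.
- Forward step: Bu3SnH and azobisisobutyronitrile turn the CH2Br group of A2 into a primary radical that adds to the ketone carbon. The cyclopropyloxy radical opens to the ester-stabilized C2 radical, and hydrogen transfer gives the 4-oxotetralin ester A1 (Dowd–Beckwith expansion).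
- Merits: ring B comes from robust five-ring chemistry. The C2 ester is epimerizable, so the 1,2-trans relation is under thermodynamic control, which is safer than the kinetic control of the chosen closure.
- Weak points: A1 lacks C10 and carries a C4 ketone the target does not have, so formylation at C3, ketone reduction, dehydration, ester reduction and acetylation must follow. The absolute configuration at C1 must come from an enantioselective Nazarov step on a very electron-rich substrate, outside the key step. Stoichiometric tin and direct reduction of the bromide add cost.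
- Comparison: against the firmer trans control here, the chosen plan delivers both stereocentres, ring B and C10 in its final place in one catalytic operation.

**Alternative 2:** C1–C2 and C3–C4 are cut together, giving the 2-benzylbenzaldehyde A4 and (E)-4-acetoxybut-2-enal A5.
- Forward step: irradiation of A4 at 365 nm gives the hydroxy-ortho-quinodimethane, which adds A5 under Ti(Oi-Pr)4 and a TADDOL ligand to give tetralin A3. The aryl-bearing diene terminus joins the β-carbon of the enal, so the regiochemistry is the natural one, and endo addition of the E-dienophile gives the 1,2-trans relation.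
- Merits: both ring bonds form at once, C9 arrives as the acetate and C10 as the aldehyde, and only dehydration and desilylation remain. In step count and convergence this road is clearly better than the chosen one.
- Weak points: the sense and level of induction rest on the geometry and facial control of an aryl-substituted photoenol, less secure than 2-methylbenzaldehydes. A5 binds titanium through one oxygen only and polymerizes and isomerizes in light. Four stereocentres arise where two are wanted, the step needs stoichiometric titanium and photochemical equipment, and the dehydration can aromatize ring B.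
- Comparison: the chosen plan offers a thermal, catalytic closure with a simple stereochemical model (shielded enamine, ring transition state), and its failures can be repaired without leaving the disconnection.

**Alternative 3:** C4–C4a is cut, leading to the aryl bromide A7 with an α-methylene aldehyde in the side chain.
- Forward step: Pd(OAc)2 with P(o-tol)3 and base gives zerovalent palladium, which inserts into the C4a–Br bond. The aryl group adds to the terminal methylene carbon in a 6-endo closure, and β-hydride elimination gives enal A6, the same compound as 23.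
- Merits: the closure gives the dienal in its final oxidation state with C9 already acetylated, so no redox change at C9 or C10 follows ring closure. Only the debenzylation of step 17 remains; in this respect the road is better.
- Weak points: both stereocentres must already stand in the open chain of A7 as an anti 3,3-diaryl-2-(acetoxymethyl) unit, for which no one-step asymmetric entry is at hand. The α-methylene aldehyde can move its double bond to the tetrasubstituted position under base or palladium hydride and so erase C2. β-Hydride elimination toward C2 and 5-exo closure compete, and the electron-rich aryl bromide inserts slowly.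
- Comparison: the chosen closure creates C1 and C2 from a precursor whose only stereocentre is destroyed in the step, whereas this road moves the stereochemical problem into acyclic chemistry.

Key step: step 12

**Remark on the chemistry:** the face of the dienamine left open by the diarylprolinol silyl ether is taken from the usual steric-shielding model of aldehyde enamines, which calls for the (R)-catalyst; should the dienamine react in the opposite sense, the (S)-catalyst is used and nothing else changes.

## Route

Step 1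
Reactants: 1 6-bromovanillin
Product: 2 4-(benzyloxy)-2-bromo-5-methoxybenzaldehyde
Conditions: BnBr, K2CO3, DMF, rt
Reagents that add atoms: benzyl bromide, BrCc1ccccc1
Why: Williamson etherification of the phenoxide; aldehyde and aryl bromide are inert, and the benzyl ether withstands every base, hydride, organolithium, acid and fluoride step up to the last one.

Step 2
Reactants: 2 4-(benzyloxy)-2-bromo-5-methoxybenzaldehyde; 3 dimethyl succinate
Product: 4 (E)-4-[4-(benzyloxy)-2-bromo-5-methoxyphenyl]-3-(methoxycarbonyl)but-3-enoic acid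
Conditions: NaOMe, MeOH, reflux; then aq. HCl
Reagents that add atoms: none
Why: Stobbe condensation: the succinate enolate adds to the non-enolizable aldehyde, the alkoxide lactonizes onto the far ester and base opens the paraconate to the half-ester. The product should be the (E)-alkene with the aryl group cis to the CH2CO2H arm, and the two arms emerge differentiated as acid (C9) and ester (C10).

Step 3
Reactants: 4 (E)-4-[4-(benzyloxy)-2-bromo-5-methoxyphenyl]-3-(methoxycarbonyl)but-3-enoic acid
Product: 5 methyl (E)-2-{[4-(benzyloxy)-2-bromo-5-methoxyphenyl]methylidene}-4-hydroxybutanoate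
Conditions: BH3·SMe2, THF, 0 °C → rt; then MeOH
Reagents that add atoms: none
Why: Chemoselective borane reduction of a carboxylic acid (through the acyloxyborane) beside a conjugated ester; the trisubstituted styrene should hydroborate far more slowly. Crude 5 is silylated at once so that it cannot lactonize.

Step 4
Reactants: 5 methyl (E)-2-{[4-(benzyloxy)-2-bromo-5-methoxyphenyl]methylidene}-4-hydroxybutanoate
Product: 6 methyl (E)-2-{[4-(benzyloxy)-2-bromo-5-methoxyphenyl]methylidene}-4-[(tert-butyldimethylsilyl)oxy]butanoate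
Conditions: TBSCl, imidazole, DMF, 0 °C → rt
Reagents that add atoms: tert-butyl(chloro)dimethylsilane, CC(C)(C)[Si](C)(C)Cl
Why: Standard silylation of a primary alcohol; the TBS group is the temporary mask of C9–OH and is the one silyl ether that step 9 removes with acid.

Step 5
Reactants: 6 methyl (E)-2-{[4-(benzyloxy)-2-bromo-5-methoxyphenyl]methylidene}-4-[(tert-butyldimethylsilyl)oxy]butanoate
Product: 7 (E)-2-{[4-(benzyloxy)-2-bromo-5-methoxyphenyl]methylidene}-4-[(tert-butyldimethylsilyl)oxy]butan-1-ol
Conditions: i-Bu2AlH, CH2Cl2, −78 → 0 °C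
Reagents that add atoms: none
Why: 1,2-Reduction of the conjugated ester to the allylic alcohol by the aluminium hydride; aryl bromide, silyl ether and alkene geometry are not touched at low temperature.

Step 6
Reactants: 7 (E)-2-{[4-(benzyloxy)-2-bromo-5-methoxyphenyl]methylidene}-4-[(tert-butyldimethylsilyl)oxy]butan-1-ol
Product: 8 (E)-1-[4-(benzyloxy)-2-bromo-5-methoxyphenyl]-4-[(tert-butyldimethylsilyl)oxy]-2-{[(tert-butyldiphenylsilyl)oxy]methyl}but-1-ene
Conditions: TBDPSCl, imidazole, DMF, rt
Reagents that add atoms: tert-butyl(chloro)diphenylsilane, CC(C)(C)[Si](Cl)(c1ccccc1)c1ccccc1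
Why: Silylation of the allylic alcohol; TBDPS is chosen for C10 because it should survive the acid that removes the alkyl TBS ether and the brief fluoride treatment that removes the aryl TBS ether.

Step 7
Reactants: 9 vanillin
Product: 10 4-[(tert-butyldimethylsilyl)oxy]-3-methoxybenzaldehyde
Conditions: TBSCl, imidazole, CH2Cl2, rt
Reagents that add atoms: tert-butyl(chloro)dimethylsilane, CC(C)(C)[Si](C)(C)Cl
Why: Silylation of the phenol removes the acidic proton before the organolithium addition and gives a group that fluoride cleaves in minutes.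

Step 8
Reactants: 8 (E)-1-[4-(benzyloxy)-2-bromo-5-methoxyphenyl]-4-[(tert-butyldimethylsilyl)oxy]-2-{[(tert-butyldiphenylsilyl)oxy]methyl}but-1-ene; 10 4-[(tert-butyldimethylsilyl)oxy]-3-methoxybenzaldehyde
Product: 12 (RS)-{5-(benzyloxy)-2-[(E)-4-[(tert-butyldimethylsilyl)oxy]-2-{[(tert-butyldiphenylsilyl)oxy]methyl}but-1-en-1-yl]-4-methoxyphenyl}{4-[(tert-butyldimethylsilyl)oxy]-3-methoxyphenyl}methanol, via aryllithium 11 (not isolated)
Conditions: n-BuLi, THF, −78 °C; then 10, −78 → −40 °C; aq. NH4Cl
Reagents that add atoms: none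
Why: Bromine–lithium exchange on the aryl bromide is faster than any deprotonation at −78 °C, and the aryllithium adds 1,2 to the aldehyde. The new carbinol centre forms as the racemate, which is immaterial because this carbon becomes trigonal in the quinone methide.

Step 9
Reactants: 12 (RS)-{5-(benzyloxy)-2-[(E)-4-[(tert-butyldimethylsilyl)oxy]-2-{[(tert-butyldiphenylsilyl)oxy]methyl}but-1-en-1-yl]-4-methoxyphenyl}{4-[(tert-butyldimethylsilyl)oxy]-3-methoxyphenyl}methanol
Product: 14 (E)-4-{4-(benzyloxy)-2-[(RS)-{4-[(tert-butyldimethylsilyl)oxy]-3-methoxyphenyl}(methoxy)methyl]-5-methoxyphenyl}-3-{[(tert-butyldiphenylsilyl)oxy]methyl}but-3-en-1-ol, via methyl ether 13 (not isolated)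
Conditions: camphorsulfonic acid (cat.), MeOH–CH2Cl2, 0 °C → rt; then Et3N
Reagents that add atoms: methanol, CO
Why: Acid-catalysed methanolysis does two jobs: the electron-rich benzhydrol ionizes (SN1) and is trapped by the solvent as methyl ether 13, an exchange that is degenerate from then on, and the primary alkyl TBS ether is solvolysed; the aryl TBS ether and the TBDPS ether should be stable to this acid. The methyl ether removes the secondary alcohol that would compete in the next oxidation and is as good a leaving group as hydroxyl for the later quinone methide formation.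

Step 10
Reactants: 14 (E)-4-{4-(benzyloxy)-2-[(RS)-{4-[(tert-butyldimethylsilyl)oxy]-3-methoxyphenyl}(methoxy)methyl]-5-methoxyphenyl}-3-{[(tert-butyldiphenylsilyl)oxy]methyl}but-3-en-1-ol
Product: 15 (E)-4-{4-(benzyloxy)-2-[(RS)-{4-[(tert-butyldimethylsilyl)oxy]-3-methoxyphenyl}(methoxy)methyl]-5-methoxyphenyl}-3-{[(tert-butyldiphenylsilyl)oxy]methyl}but-3-enal
Conditions: Dess–Martin periodinane, NaHCO3, CH2Cl2, 0 °C → rt
Reagents that add atoms: none
Why: Buffered periodinane oxidation is the standard way to β,γ-unsaturated aldehydes without double-bond migration; the only free hydroxyl is on C9 and no free phenol is present.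

Step 11
Reactants: 15 (E)-4-{4-(benzyloxy)-2-[(RS)-{4-[(tert-butyldimethylsilyl)oxy]-3-methoxyphenyl}(methoxy)methyl]-5-methoxyphenyl}-3-{[(tert-butyldiphenylsilyl)oxy]methyl}but-3-enal
Product: 16 (E)-4-{4-(benzyloxy)-2-[(RS)-(4-hydroxy-3-methoxyphenyl)(methoxy)methyl]-5-methoxyphenyl}-3-{[(tert-butyldiphenylsilyl)oxy]methyl}but-3-enal
Conditions: Bu4NF, AcOH, THF, −20 → 0 °C
Reagents that add atoms: none
Why: Fluoride cleaves an aryl silyl ether far faster than a primary TBDPS ether because phenoxide is the better leaving group. The acetic acid buffer protonates the phenoxide at once, so it should neither expel methoxide prematurely nor enolize the aldehyde; 16 is used without storage.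

Step 12
Reactants: 16 (E)-4-{4-(benzyloxy)-2-[(RS)-(4-hydroxy-3-methoxyphenyl)(methoxy)methyl]-5-methoxyphenyl}-3-{[(tert-butyldiphenylsilyl)oxy]methyl}but-3-enal
Product: 19 [(1S,2R)-7-(benzyloxy)-3-{[(tert-butyldiphenylsilyl)oxy]methyl}-1-(4-hydroxy-3-methoxyphenyl)-6-methoxy-1,2-dihydronaphthalen-2-yl]methanol, via para-quinone methide 17 (not isolated), via aldehyde 18 (not isolated)
Conditions: (R)-2-[diphenyl(trimethylsilyloxy)methyl]pyrrolidine (20 mol %), CF3CO2H (30 mol %), CH2Cl2 (0.02 M), −20 °C → rt; then MeOH, NaBH4, 0 °C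
Reagents that add atoms: none
Why: CF3CO2H ionizes the 4-hydroxybenzhydryl methyl ether of 16 with loss of methanol to the neutral para-quinone methide 17 (exocyclic carbon = C1), while the secondary amine condenses with the C9 aldehyde to an (E)-dienamine whose α-carbon C2 adds to C1 in a 1,6-addition that restores the phenol; hydrolysis of the iminium ion frees 18 and the catalyst. The closest known reaction type is the diarylprolinol silyl ether-catalysed α-alkylation of aldehydes and of dienamines with para-quinone methides and with benzhydryl cations generated by acid, here run within one molecule. Ring B closes in a 6-exo-trig mode (6-(enolexo)-exo-trig: the attacked C1=C bond of the quinone methide and the enamine C=C both lie outside the new ring). C2 is set by the catalyst: the diphenyl(silyloxy)methyl group covers one face of the s-trans (E)-enamine, and the (R)-catalyst should leave the Re face of C2 open, which gives 2R. C1 is set by the ring closure: in the half-chair transition state the quinoid ring on C1 and the N–CH= unit on C2 stay apart, which should give the 1,2-trans product (1S). The step needs α- over γ-attack of the dienamine, closure over intermolecular capture of 17, and no loss of C2 afterwards: γ-attack at C4 would make a four-membered ring, the (E)-C3=C4 bond on ring A holds C2 next to C1 and the run is dilute, and NaBH4 added to the same flask reduces the α-branched β,γ-unsaturated aldehyde 18 to 19 before it can epimerize or conjugate.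

Step 13
Reactants: 19 [(1S,2R)-7-(benzyloxy)-3-{[(tert-butyldiphenylsilyl)oxy]methyl}-1-(4-hydroxy-3-methoxyphenyl)-6-methoxy-1,2-dihydronaphthalen-2-yl]methanol
Product: 20 [(1S,2R)-7-(benzyloxy)-1-[4-(benzyloxy)-3-methoxyphenyl]-3-{[(tert-butyldiphenylsilyl)oxy]methyl}-6-methoxy-1,2-dihydronaphthalen-2-yl]methanol
Conditions: BnBr, K2CO3, DMF, rt
Reagents that add atoms: benzyl bromide, BrCc1ccccc1
Why: Carbonate deprotonates only the phenol, so Williamson benzylation is selective over the primary alcohol; neither stereocentre is acidic once C9 is an alcohol.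

Step 14
Reactants: 20 [(1S,2R)-7-(benzyloxy)-1-[4-(benzyloxy)-3-methoxyphenyl]-3-{[(tert-butyldiphenylsilyl)oxy]methyl}-6-methoxy-1,2-dihydronaphthalen-2-yl]methanol
Product: 21 [(1S,2R)-7-(benzyloxy)-1-[4-(benzyloxy)-3-methoxyphenyl]-3-{[(tert-butyldiphenylsilyl)oxy]methyl}-6-methoxy-1,2-dihydronaphthalen-2-yl]methyl acetate
Conditions: Ac2O, pyridine, 4-(dimethylamino)pyridine (cat.), CH2Cl2, 0 °C → rt
Reagents that add atoms: acetic anhydride, CC(=O)OC(C)=O
Why: Acylation of the only free hydroxyl; C10 is still silylated, so the acetate can go nowhere but C9.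

Step 15
Reactants: 21 [(1S,2R)-7-(benzyloxy)-1-[4-(benzyloxy)-3-methoxyphenyl]-3-{[(tert-butyldiphenylsilyl)oxy]methyl}-6-methoxy-1,2-dihydronaphthalen-2-yl]methyl acetate
Product: 22 [(1S,2R)-7-(benzyloxy)-1-[4-(benzyloxy)-3-methoxyphenyl]-3-(hydroxymethyl)-6-methoxy-1,2-dihydronaphthalen-2-yl]methyl acetate
Conditions: Bu4NF, AcOH, THF, rt
Reagents that add atoms: none
Why: Fluoride desilylation; the acetic acid buffer keeps the medium from cleaving the acetate or moving it to the freed C10 hydroxyl, which is four atoms away.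

Step 16
Reactants: 22 [(1S,2R)-7-(benzyloxy)-1-[4-(benzyloxy)-3-methoxyphenyl]-3-(hydroxymethyl)-6-methoxy-1,2-dihydronaphthalen-2-yl]methyl acetate
Product: 23 [(1S,2R)-7-(benzyloxy)-1-[4-(benzyloxy)-3-methoxyphenyl]-3-formyl-6-methoxy-1,2-dihydronaphthalen-2-yl]methyl acetate
Conditions: MnO2, CH2Cl2, rt
Reagents that add atoms: none
Why: Selective oxidation of an allylic alcohol on the MnO2 surface under neutral conditions; the reagent is mild enough that ring B should not be dehydrogenated, and C2 is not α to the new carbonyl group.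

Step 17
Reactants: 23 [(1S,2R)-7-(benzyloxy)-1-[4-(benzyloxy)-3-methoxyphenyl]-3-formyl-6-methoxy-1,2-dihydronaphthalen-2-yl]methyl acetate
Product: 24 [(1S,2R)-3-formyl-7-hydroxy-1-(4-hydroxy-3-methoxyphenyl)-6-methoxy-1,2-dihydronaphthalen-2-yl]methyl acetate
Conditions: BCl3, C6HMe5, CH2Cl2, −78 °C; then MeOH
Reagents that add atoms: none
Why: Lewis acid cleavage of aryl benzyl ethers at low temperature, with pentamethylbenzene taking up the benzyl cations so that they do not alkylate the electron-rich rings; acetate, methyl ethers and the enal should survive at −78 °C, and no hydrogen or oxidant touches ring B.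

## Compound list

1 | 6-bromovanillin (2-bromo-4-hydroxy-5-methoxybenzaldehyde) | COc1cc(C=O)c(Br)cc1O | starting material
2 | 4-(benzyloxy)-2-bromo-5-methoxybenzaldehyde | COc1cc(C=O)c(Br)cc1OCc2ccccc2 | intermediate
3 | dimethyl succinate | COC(=O)CCC(=O)OC | starting material
4 | (E)-4-[4-(benzyloxy)-2-bromo-5-methoxyphenyl]-3-(methoxycarbonyl)but-3-enoic acid | OC(=O)C/C(C(=O)OC)=C\c1cc(OC)c(OCc2ccccc2)cc1Br | intermediate
5 | methyl (E)-2-{[4-(benzyloxy)-2-bromo-5-methoxyphenyl]methylidene}-4-hydroxybutanoate | OCC/C(C(=O)OC)=C\c1cc(OC)c(OCc2ccccc2)cc1Br | intermediate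
6 | methyl (E)-2-{[4-(benzyloxy)-2-bromo-5-methoxyphenyl]methylidene}-4-[(tert-butyldimethylsilyl)oxy]butanoate | CC(C)(C)[Si](C)(C)OCC/C(C(=O)OC)=C\c1cc(OC)c(OCc2ccccc2)cc1Br | intermediate
7 | (E)-2-{[4-(benzyloxy)-2-bromo-5-methoxyphenyl]methylidene}-4-[(tert-butyldimethylsilyl)oxy]butan-1-ol | CC(C)(C)[Si](C)(C)OCC/C(CO)=C\c1cc(OC)c(OCc2ccccc2)cc1Br | intermediate
8 | (E)-1-[4-(benzyloxy)-2-bromo-5-methoxyphenyl]-4-[(tert-butyldimethylsilyl)oxy]-2-{[(tert-butyldiphenylsilyl)oxy]methyl}but-1-ene | CC(C)(C)[Si](C)(C)OCC/C(CO[Si](c2ccccc2)(c3ccccc3)C(C)(C)C)=C\c1cc(OC)c(OCc4ccccc4)cc1Br | intermediate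
9 | vanillin (4-hydroxy-3-methoxybenzaldehyde) | COc1cc(C=O)ccc1O | starting material
10 | 4-[(tert-butyldimethylsilyl)oxy]-3-methoxybenzaldehyde | COc1cc(C=O)ccc1O[Si](C)(C)C(C)(C)C | intermediate
11 | {5-(benzyloxy)-2-[(E)-4-[(tert-butyldimethylsilyl)oxy]-2-{[(tert-butyldiphenylsilyl)oxy]methyl}but-1-en-1-yl]-4-methoxyphenyl}lithium | [Li]c1cc(OCc2ccccc2)c(OC)cc1/C=C(\CCO[Si](C)(C)C(C)(C)C)CO[Si](c3ccccc3)(c4ccccc4)C(C)(C)C | intermediate (not isolated)
12 | (RS)-{5-(benzyloxy)-2-[(E)-4-[(tert-butyldimethylsilyl)oxy]-2-{[(tert-butyldiphenylsilyl)oxy]methyl}but-1-en-1-yl]-4-methoxyphenyl}{4-[(tert-butyldimethylsilyl)oxy]-3-methoxyphenyl}methanol | COc1cc(C(O)c2cc(OCc3ccccc3)c(OC)cc2/C=C(\CCO[Si](C)(C)C(C)(C)C)CO[Si](c4ccccc4)(c5ccccc5)C(C)(C)C)ccc1O[Si](C)(C)C(C)(C)C | intermediate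
13 | methyl ether of 12: (E)-1-{4-(benzyloxy)-2-[(RS)-{4-[(tert-butyldimethylsilyl)oxy]-3-methoxyphenyl}(methoxy)methyl]-5-methoxyphenyl}-4-[(tert-butyldimethylsilyl)oxy]-2-{[(tert-butyldiphenylsilyl)oxy]methyl}but-1-ene | COc1cc(C(OC)c2cc(OCc3ccccc3)c(OC)cc2/C=C(\CCO[Si](C)(C)C(C)(C)C)CO[Si](c4ccccc4)(c5ccccc5)C(C)(C)C)ccc1O[Si](C)(C)C(C)(C)C | intermediate (not isolated)
14 | (E)-4-{4-(benzyloxy)-2-[(RS)-{4-[(tert-butyldimethylsilyl)oxy]-3-methoxyphenyl}(methoxy)methyl]-5-methoxyphenyl}-3-{[(tert-butyldiphenylsilyl)oxy]methyl}but-3-en-1-ol | COc1cc(C(OC)c2cc(OCc3ccccc3)c(OC)cc2/C=C(\CCO)CO[Si](c4ccccc4)(c5ccccc5)C(C)(C)C)ccc1O[Si](C)(C)C(C)(C)C | intermediate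
15 | (E)-4-{4-(benzyloxy)-2-[(RS)-{4-[(tert-butyldimethylsilyl)oxy]-3-methoxyphenyl}(methoxy)methyl]-5-methoxyphenyl}-3-{[(tert-butyldiphenylsilyl)oxy]methyl}but-3-enal | COc1cc(C(OC)c2cc(OCc3ccccc3)c(OC)cc2/C=C(\CC=O)CO[Si](c4ccccc4)(c5ccccc5)C(C)(C)C)ccc1O[Si](C)(C)C(C)(C)C | intermediate
16 | (E)-4-{4-(benzyloxy)-2-[(RS)-(4-hydroxy-3-methoxyphenyl)(methoxy)methyl]-5-methoxyphenyl}-3-{[(tert-butyldiphenylsilyl)oxy]methyl}but-3-enal (key-step precursor) | COc1cc(C(OC)c2cc(OCc3ccccc3)c(OC)cc2/C=C(\CC=O)CO[Si](c4ccccc4)(c5ccccc5)C(C)(C)C)ccc1O | intermediate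
17 | para-quinone methide: (E)-4-{4-(benzyloxy)-5-methoxy-2-[(3-methoxy-4-oxocyclohexa-2,5-dien-1-ylidene)methyl]phenyl}-3-{[(tert-butyldiphenylsilyl)oxy]methyl}but-3-enal | COC1=CC(C=CC1=O)=Cc2cc(OCc3ccccc3)c(OC)cc2/C=C(\CC=O)CO[Si](c4ccccc4)(c5ccccc5)C(C)(C)C | intermediate (not isolated)
18 | (1S,2R)-7-(benzyloxy)-3-{[(tert-butyldiphenylsilyl)oxy]methyl}-1-(4-hydroxy-3-methoxyphenyl)-6-methoxy-1,2-dihydronaphthalene-2-carbaldehyde (key-step product) | COc1cc([C@H]2c3cc(OCc4ccccc4)c(OC)cc3C=C(CO[Si](c5ccccc5)(c6ccccc6)C(C)(C)C)[C@@H]2C=O)ccc1O | intermediate (not isolated)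
19 | [(1S,2R)-7-(benzyloxy)-3-{[(tert-butyldiphenylsilyl)oxy]methyl}-1-(4-hydroxy-3-methoxyphenyl)-6-methoxy-1,2-dihydronaphthalen-2-yl]methanol | COc1cc([C@H]2c3cc(OCc4ccccc4)c(OC)cc3C=C(CO[Si](c5ccccc5)(c6ccccc6)C(C)(C)C)[C@@H]2CO)ccc1O | intermediate
20 | [(1S,2R)-7-(benzyloxy)-1-[4-(benzyloxy)-3-methoxyphenyl]-3-{[(tert-butyldiphenylsilyl)oxy]methyl}-6-methoxy-1,2-dihydronaphthalen-2-yl]methanol | COc1cc([C@H]2c3cc(OCc4ccccc4)c(OC)cc3C=C(CO[Si](c5ccccc5)(c6ccccc6)C(C)(C)C)[C@@H]2CO)ccc1OCc7ccccc7 | intermediate
21 | [(1S,2R)-7-(benzyloxy)-1-[4-(benzyloxy)-3-methoxyphenyl]-3-{[(tert-butyldiphenylsilyl)oxy]methyl}-6-methoxy-1,2-dihydronaphthalen-2-yl]methyl acetate | COc1cc([C@H]2c3cc(OCc4ccccc4)c(OC)cc3C=C(CO[Si](c5ccccc5)(c6ccccc6)C(C)(C)C)[C@@H]2COC(C)=O)ccc1OCc7ccccc7 | intermediate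
22 | [(1S,2R)-7-(benzyloxy)-1-[4-(benzyloxy)-3-methoxyphenyl]-3-(hydroxymethyl)-6-methoxy-1,2-dihydronaphthalen-2-yl]methyl acetate | COc1cc([C@H]2c3cc(OCc4ccccc4)c(OC)cc3C=C(CO)[C@@H]2COC(C)=O)ccc1OCc5ccccc5 | intermediate
23 | [(1S,2R)-7-(benzyloxy)-1-[4-(benzyloxy)-3-methoxyphenyl]-3-formyl-6-methoxy-1,2-dihydronaphthalen-2-yl]methyl acetate | COc1cc([C@H]2c3cc(OCc4ccccc4)c(OC)cc3C=C(C=O)[C@@H]2COC(C)=O)ccc1OCc5ccccc5 | intermediate
24 | [(1S,2R)-3-formyl-7-hydroxy-1-(4-hydroxy-3-methoxyphenyl)-6-methoxy-1,2-dihydronaphthalen-2-yl]methyl acetate | COc1cc([C@H]2c3cc(O)c(OC)cc3C=C(C=O)[C@@H]2COC(C)=O)ccc1O | target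

## Step count and least certain steps

Total: 17 steps. Longest linear sequence: 16 steps (steps 1–6 and 8–17, from 1); step 7 is a one-step side branch.

**Step 12 (key step).** Three things may go wrong:
- Face selection at C2 may be poor, because a dienamine is less tightly shielded than a simple enamine.
- The trans preference in the closure may be low; the cis product would not be repaired by epimerization at C2, since that would invert the wrong centre.
- The quinone methide may be captured between molecules by phenol, methanol or the amine, giving oligomers.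

Fallback (sets out from 14, returns at 19): the aldehyde enamine is replaced by an imide enolate under auxiliary control.
- 14 is oxidized in two stages (Dess–Martin periodinane, then NaClO2, NaH2PO4, 2-methyl-2-butene) to the carboxylic acid (E)-4-{4-(benzyloxy)-2-[(RS)-{4-[(tert-butyldimethylsilyl)oxy]-3-methoxyphenyl}(methoxy)methyl]-5-methoxyphenyl}-3-{[(tert-butyldiphenylsilyl)oxy]methyl}but-3-enoic acid F1.
- The mixed pivalic anhydride of F1 acylates lithiated (R)-4-benzyl-1,3-oxazolidin-2-one to give the N-acyl oxazolidinone F2.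
- TiCl4 and i-Pr2NEt form the chlorotitanium Z-enolate while TiCl4 ionizes the benzhydryl methyl ether. The enolate face away from the benzyl group should close ring B to the trans imide F3. Alkylation of titanium imide enolates by diarylmethyl methyl ethers is a known SN1-type process.
- LiBH4 removes the auxiliary to give the primary alcohol F4, the guaiacyl TBS ether of 19, and Bu4NF with AcOH at 0 °C gives 19.

**Step 9.** The benzhydryl cation forms reversibly many times in acidic methanol. Capture by the neighbouring alkene or an arene, or slow loss of the aryl silyl group through the cation, would accumulate, and the TBDPS ether could begin to solvolyse if the reaction is run long.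

Fallback (sets out from 8, returns at 19 through 17): the carbinol is kept free and no acid touches the coupled product.
- Camphorsulfonic acid in methanol removes the alkyl TBS group of 8 to give (E)-4-[4-(benzyloxy)-2-bromo-5-methoxyphenyl]-3-{[(tert-butyldiphenylsilyl)oxy]methyl}but-3-en-1-ol F5.
- Two equivalents of n-BuLi (alkoxide, then bromine–lithium exchange) and 10 give the diol F6.
- Cu(MeCN)4OTf, 2,2'-bipyridine, 2,2,6,6-tetramethylpiperidin-1-oxyl and N-methylimidazole under air should oxidize only the primary alcohol, giving the hydroxy aldehyde F7.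
- Bu4NF with AcOH frees the phenol to give the carbinol F8. Under the conditions of step 12, F8 loses water to the same quinone methide 17 and gives 19.

**Step 3.** Borane may hydroborate the styrene if left too long, and the γ-hydroxy ester may close to the α-arylidene lactone before silylation, which would merge the two arms again. Any Z-isomer from step 2 would also be carried along.

Fallback (sets out from 2, returns at 6): the olefin is built with the C9 arm already protected. The phosphonate methyl 4-[(tert-butyldimethylsilyl)oxy]-2-(dimethoxyphosphoryl)butanoate F9 is made from trimethyl phosphonoacetate and tert-butyl(2-iodoethoxy)dimethylsilane with NaH. A Horner–Wadsworth–Emmons reaction of F9 with 2 (NaH, THF) gives 6 directly, bypassing steps 2–4.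

**Step 17.** BCl3 meets the dienal, the acetate and two electron-rich rings at once. Benzyl transfer to the rings, partial cleavage of the acetate or of a methyl ether, or acid-induced aromatization of ring B may occur.

Fallback (sets out from 21, returns at 24): the benzyl ethers are removed before the enal exists.
- BCl3 with pentamethylbenzene at −78 °C converts 21 into the bisphenol [(1S,2R)-3-{[(tert-butyldiphenylsilyl)oxy]methyl}-7-hydroxy-1-(4-hydroxy-3-methoxyphenyl)-6-methoxy-1,2-dihydronaphthalen-2-yl]methyl acetate F10.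
- Bu4NF with AcOH gives the allylic alcohol [(1S,2R)-7-hydroxy-1-(4-hydroxy-3-methoxyphenyl)-3-(hydroxymethyl)-6-methoxy-1,2-dihydronaphthalen-2-yl]methyl acetate F11.
- MnO2 oxidizes the allylic alcohol of F11 in the presence of the free phenols to give 24.

## Further compounds

F1 | step 12 | (E)-4-{4-(benzyloxy)-2-[(RS)-{4-[(tert-butyldimethylsilyl)oxy]-3-methoxyphenyl}(methoxy)methyl]-5-methoxyphenyl}-3-{[(tert-butyldiphenylsilyl)oxy]methyl}but-3-enoic acid | COc1cc(C(OC)c2cc(OCc3ccccc3)c(OC)cc2/C=C(\CC(O)=O)CO[Si](c4ccccc4)(c5ccccc5)C(C)(C)C)ccc1O[Si](C)(C)C(C)(C)C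
F2 | step 12 | (R)-4-benzyl-3-[(E)-4-{4-(benzyloxy)-2-[(RS)-{4-[(tert-butyldimethylsilyl)oxy]-3-methoxyphenyl}(methoxy)methyl]-5-methoxyphenyl}-3-{[(tert-butyldiphenylsilyl)oxy]methyl}but-3-enoyl]-1,3-oxazolidin-2-one | COc1cc(C(OC)c2cc(OCc3ccccc3)c(OC)cc2/C=C(\CC(=O)N6C(=O)OC[C@H]6Cc7ccccc7)CO[Si](c4ccccc4)(c5ccccc5)C(C)(C)C)ccc1O[Si](C)(C)C(C)(C)C
F3 | step 12 | (R)-4-benzyl-3-{[(1S,2R)-7-(benzyloxy)-1-{4-[(tert-butyldimethylsilyl)oxy]-3-methoxyphenyl}-3-{[(tert-butyldiphenylsilyl)oxy]methyl}-6-methoxy-1,2-dihydronaphthalen-2-yl]carbonyl}-1,3-oxazolidin-2-one | COc1cc([C@H]2c3cc(OCc4ccccc4)c(OC)cc3C=C(CO[Si](c5ccccc5)(c6ccccc6)C(C)(C)C)[C@@H]2C(=O)N7C(=O)OC[C@H]7Cc8ccccc8)ccc1O[Si](C)(C)C(C)(C)C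
F4 | step 12 | [(1S,2R)-7-(benzyloxy)-1-{4-[(tert-butyldimethylsilyl)oxy]-3-methoxyphenyl}-3-{[(tert-butyldiphenylsilyl)oxy]methyl}-6-methoxy-1,2-dihydronaphthalen-2-yl]methanol | COc1cc([C@H]2c3cc(OCc4ccccc4)c(OC)cc3C=C(CO[Si](c5ccccc5)(c6ccccc6)C(C)(C)C)[C@@H]2CO)ccc1O[Si](C)(C)C(C)(C)C
F5 | step 9 | (E)-4-[4-(benzyloxy)-2-bromo-5-methoxyphenyl]-3-{[(tert-butyldiphenylsilyl)oxy]methyl}but-3-en-1-ol | OCC/C(CO[Si](c2ccccc2)(c3ccccc3)C(C)(C)C)=C\c1cc(OC)c(OCc4ccccc4)cc1Br
F6 | step 9 | (E)-4-{4-(benzyloxy)-2-[(RS)-{4-[(tert-butyldimethylsilyl)oxy]-3-methoxyphenyl}(hydroxy)methyl]-5-methoxyphenyl}-3-{[(tert-butyldiphenylsilyl)oxy]methyl}but-3-en-1-ol | COc1cc(C(O)c2cc(OCc3ccccc3)c(OC)cc2/C=C(\CCO)CO[Si](c4ccccc4)(c5ccccc5)C(C)(C)C)ccc1O[Si](C)(C)C(C)(C)C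
F7 | step 9 | (E)-4-{4-(benzyloxy)-2-[(RS)-{4-[(tert-butyldimethylsilyl)oxy]-3-methoxyphenyl}(hydroxy)methyl]-5-methoxyphenyl}-3-{[(tert-butyldiphenylsilyl)oxy]methyl}but-3-enal | COc1cc(C(O)c2cc(OCc3ccccc3)c(OC)cc2/C=C(\CC=O)CO[Si](c4ccccc4)(c5ccccc5)C(C)(C)C)ccc1O[Si](C)(C)C(C)(C)C
F8 | step 9 | (E)-4-{4-(benzyloxy)-2-[(RS)-hydroxy(4-hydroxy-3-methoxyphenyl)methyl]-5-methoxyphenyl}-3-{[(tert-butyldiphenylsilyl)oxy]methyl}but-3-enal | COc1cc(C(O)c2cc(OCc3ccccc3)c(OC)cc2/C=C(\CC=O)CO[Si](c4ccccc4)(c5ccccc5)C(C)(C)C)ccc1O
F9 | step 3 | methyl 4-[(tert-butyldimethylsilyl)oxy]-2-(dimethoxyphosphoryl)butanoate | COC(=O)C(CCO[Si](C)(C)C(C)(C)C)P(=O)(OC)OC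
F10 | step 17 | [(1S,2R)-3-{[(tert-butyldiphenylsilyl)oxy]methyl}-7-hydroxy-1-(4-hydroxy-3-methoxyphenyl)-6-methoxy-1,2-dihydronaphthalen-2-yl]methyl acetate | COc1cc([C@H]2c3cc(O)c(OC)cc3C=C(CO[Si](c4ccccc4)(c5ccccc5)C(C)(C)C)[C@@H]2COC(C)=O)ccc1O
F11 | step 17 | [(1S,2R)-7-hydroxy-1-(4-hydroxy-3-methoxyphenyl)-3-(hydroxymethyl)-6-methoxy-1,2-dihydronaphthalen-2-yl]methyl acetate | COc1cc([C@H]2c3cc(O)c(OC)cc3C=C(CO)[C@@H]2COC(C)=O)ccc1O
A1 | alternative 1 | methyl (1S,2S)-7-(benzyloxy)-1-[4-(benzyloxy)-3-methoxyphenyl]-6-methoxy-4-oxo-1,2,3,4-tetrahydronaphthalene-2-carboxylate (1,2-trans) | COc1cc([C@H]2c3cc(OCc4ccccc4)c(OC)cc3C(=O)C[C@@H]2C(=O)OC)ccc1OCc5ccccc5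
A2 | alternative 1 | methyl 5-(benzyloxy)-3-[4-(benzyloxy)-3-methoxyphenyl]-2-(bromomethyl)-6-methoxy-1-oxo-2,3-dihydro-1H-indene-2-carboxylate (C3 configured as C1 of the target, C2 immaterial) | COc1cc([C@H]2c3cc(OCc4ccccc4)c(OC)cc3C(=O)C2(CBr)C(=O)OC)ccc1OCc5ccccc5
A3 | alternative 2 | [(1S,2R,3S,4S)-7-[(tert-butyldimethylsilyl)oxy]-1-{4-[(tert-butyldimethylsilyl)oxy]-3-methoxyphenyl}-3-formyl-4-hydroxy-6-methoxy-1,2,3,4-tetrahydronaphthalen-2-yl]methyl acetate | COc1cc([C@H]2c3cc(O[Si](C)(C)C(C)(C)C)c(OC)cc3[C@@H](O)[C@@H](C=O)[C@@H]2COC(C)=O)ccc1O[Si](C)(C)C(C)(C)C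
A4 | alternative 2 | 4-[(tert-butyldimethylsilyl)oxy]-2-{4-[(tert-butyldimethylsilyl)oxy]-3-methoxybenzyl}-5-methoxybenzaldehyde | COc1cc(Cc2cc(O[Si](C)(C)C(C)(C)C)c(OC)cc2C=O)ccc1O[Si](C)(C)C(C)(C)C
A5 | alternative 2 | (E)-4-oxobut-2-en-1-yl acetate ((E)-4-acetoxybut-2-enal) | CC(=O)OC/C=C/C=O
A6 | alternative 3 | [(1S,2R)-7-(benzyloxy)-1-[4-(benzyloxy)-3-methoxyphenyl]-3-formyl-6-methoxy-1,2-dihydronaphthalen-2-yl]methyl acetate (identical with 23) | COc1cc([C@H]2c3cc(OCc4ccccc4)c(OC)cc3C=C(C=O)[C@@H]2COC(C)=O)ccc1OCc5ccccc5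
A7 | alternative 3 | (2R)-2-{(S)-[4-(benzyloxy)-3-methoxyphenyl][5-(benzyloxy)-2-bromo-4-methoxyphenyl]methyl}-3-formylbut-3-en-1-yl acetate | COc1cc([C@@H](c2cc(OCc3ccccc3)c(OC)cc2Br)[C@@H](COC(C)=O)C(=C)C=O)ccc1OCc4ccccc4
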